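**Plan**

- Retrosynthesis: once the three phenols are unmasked, ring A is cut at C8–C8a and C4a–C5. This is possible because C5 (OMe), C6 (prenyl) and C7 (OH) follow one another exactly as C1, C2 and C3 of a 1,1-dimethoxy-2-prenyl-3-silyloxybuta-1,3-diene, and because C4a=C8a is an enone double bond of a 4-pyranone (ring C).
- The remaining cuts are C3–C1' (ring B boronate plus 3,5-dibromo-4-pyranone), the silyl enol ether and C-acetyl bonds of the diene, and the C–C bond between a homoprenyl Grignard reagent and an orthocarbonate carbon.
- Forward: ring C is bought as 4-pyranone and dibrominated, and ring B is attached by one Suzuki–Miyaura coupling. Ring A is then annulated onto the silyl-triflate-activated bromopyranone and made aromatic by loss of methanol and HBr, and one fluoride treatment frees the phenols.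
- Stereochemistry: the target has no stereocenter and no stereogenic double bond. The two ring-fusion centers that appear during the annulation are racemic and are erased on aromatization.

Key step: step 9

**Route**

Step 1
Reactants: 1 4-bromoresorcinol (4-bromobenzene-1,3-diol)
Product: 2 bis-silyl ether 1-bromo-2,4-bis(triisopropylsilyloxy)benzene
Conditions: TIPSCl (2.4 equiv), imidazole (5 equiv), DMF, rt to 40 °C
Reagents that add atoms: triisopropylsilyl chloride, CC(C)[Si](Cl)(C(C)C)C(C)C
Why: Silylation of phenols with a silyl chloride and imidazole; TIPS ethers are chosen because they withstand the acetate and phosphate bases of steps 2 and 4 and the silyl triflate of step 9, where acetal-type phenol protection would be opened, and because they fall to fluoride at the end.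

Step 2
Reactants: 2 1-bromo-2,4-bis(triisopropylsilyloxy)benzene
Product: 3 ring B boronate 2-[2,4-bis(triisopropylsilyloxy)phenyl]-4,4,5,5-tetramethyl-1,3,2-dioxaborolane
Conditions: B2pin2 (1.2 equiv), Pd(dppf)Cl2 (5 mol %), KOAc (3 equiv), 1,4-dioxane, 90 °C
Reagents that add atoms: bis(pinacolato)diboron, CC1(C)OB(OC1(C)C)B1OC(C)(C)C(C)(C)O1
Why: Miyaura borylation of an aryl bromide with B2pin2 under palladium catalysis and KOAc, which avoids an ortho-silyloxy aryllithium that would suffer silyl migration from oxygen to carbon.

Step 3
Reactants: 4 4H-pyran-4-one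
Product: 5 dibromide 3,5-dibromo-4H-pyran-4-one
Conditions: Br2 (2.1 equiv), CH2Cl2, 0 °C to rt; then Et3N, 0 °C
Reagents that add atoms: bromine, BrBr
Why: Bromine adds across each enol ether double bond and Et3N then removes HBr by an E1cB path (alpha-bromination of a vinylogous ester by addition–elimination, the reaction that turns chromone into 3-bromochromone), so that both alpha carbons of the symmetric pyranone end up brominated.

Step 4
Reactants: 5 3,5-dibromo-4H-pyran-4-one (2.5 equiv, excess recovered); 3 ring B boronate
Product: 6 aryl bromopyranone 3-bromo-5-[2,4-bis(triisopropylsilyloxy)phenyl]-4H-pyran-4-one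
Conditions: Pd(OAc)2 (5 mol %), SPhos (10 mol %), K3PO4, toluene/H2O, 60 °C
Reagents that add atoms: none
Why: Suzuki–Miyaura coupling of an alpha-bromo enone with an ortho-substituted aryl boronate, for which the SPhos-based catalyst is suited; the excess of the symmetric dibromide 5 and the greater bulk and electron density of 6 should hold the reaction at mono-arylation, and the TIPS ethers tolerate aqueous phosphate.

Step 5
Reactants: 7 5-bromo-2-methylpent-2-ene (homoprenyl bromide)
Product: 9 trimethyl ortho-5-methylhex-4-enoate (1,1,1-trimethoxy-5-methylhex-4-ene), via homoprenylmagnesium bromide 8 (not isolated)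
Conditions: Mg, THF, 40 °C; then C(OMe)4, toluene, 80 °C; basic aqueous work-up
Reagents that add atoms: tetramethyl orthocarbonate, COC(OC)(OC)OC; magnesium, [Mg] (held in intermediate 8 only)
Why: Tschitschibabin orthoester synthesis: the Grignard reagent 8 replaces one methoxide of the orthocarbonate, and the orthoester formed is much less electrophilic than the orthocarbonate, so that addition stops after one C–C bond; a basic work-up keeps the orthoester intact.

Step 6
Reactants: 9 trimethyl ortho-5-methylhex-4-enoate
Product: 10 ketene acetal 1,1-dimethoxy-5-methylhexa-1,4-diene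
Conditions: TMSOTf (1.1 equiv, added slowly), iPr2NEt (1.3 equiv), CH2Cl2, −20 °C to rt; distillation
Reagents that add atoms: none
Why: Silyl-triflate-mediated elimination of methanol, the method that converts acetals into enol ethers and ortho esters into ketene acetals: TMSOTf removes one methoxide as MeOSiMe3 and iPr2NEt deprotonates the dialkoxycarbenium ion at C2; slow addition of the triflate to substrate and excess base keeps the cation from meeting the ketene acetal already formed.

Step 7
Reactants: 10 1,1-dimethoxy-5-methylhexa-1,4-diene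
Product: 11 acylketene acetal 3-(dimethoxymethylene)-6-methylhept-5-en-2-one
Conditions: AcCl (1.1 equiv), 2,6-lutidine (1.3 equiv), CH2Cl2, −40 °C to 0 °C
Reagents that add atoms: acetyl chloride, CC(Cl)=O
Why: C-Acylation of a ketene acetal by an acid chloride: the nucleophilic beta carbon of 10 attacks acetyl chloride, and the alpha proton of the resulting acyl dialkoxycarbenium ion is so acidic that the hindered pyridine base removes it before chloride can demethylate the cation, which gives the push–pull acylketene acetal; 2,6-lutidine is used because it does not turn acetyl chloride into ketene.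

Step 8
Reactants: 11 3-(dimethoxymethylene)-6-methylhept-5-en-2-one
Product: 12 diene 3-(tert-butyldimethylsilyloxy)-1,1-dimethoxy-2-(3-methylbut-2-en-1-yl)buta-1,3-diene
Conditions: TBSOTf (1.1 equiv), Et3N (1.5 equiv), Et2O, 0 °C; used directly after filtration and concentration
Reagents that add atoms: tert-butyldimethylsilyl triflate, CC(C)(C)[Si](C)(C)OS(=O)(=O)C(F)(F)F
Why: Silyl enol ether formation from a methyl ketone with a silyl triflate and an amine, the way 1-alkoxy- and 1,1-dialkoxy-3-silyloxy dienes are usually made; the methyl group is the only enolizable position because C3 is fully substituted, so a single diene results.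

Step 9
Reactants: 6 3-bromo-5-[2,4-bis(triisopropylsilyloxy)phenyl]-4H-pyran-4-one; 12 3-(tert-butyldimethylsilyloxy)-1,1-dimethoxy-2-prenylbuta-1,3-diene (1.5 equiv)
Product: 15 protected isoflavone 7-(tert-butyldimethylsilyloxy)-5-methoxy-6-prenyl-3-[2,4-bis(triisopropylsilyloxy)phenyl]-4H-chromen-4-one, via silyloxypyrylium triflate 13 (not isolated), via cis-fused bromo ketal adduct 14 (not isolated)
Conditions: TBSOTf (1.0 equiv), CH2Cl2, 0 °C to rt; then 2,6-lutidine, 12, −78 °C to rt; then DBU, rt
Reagents that add atoms: tert-butyldimethylsilyl triflate, CC(C)(C)[Si](C)(C)OS(=O)(=O)C(F)(F)F (its atoms are held in intermediate 13 only; none remain in 15)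
Why: Proposed new method: silylation of the carbonyl oxygen of 6, its most basic site, gives pyrylium salt 13, whose C2 (the future C8a) takes the nucleophilic CH2 terminus of 12 in a vinylogous Mukaiyama–Michael addition, and the dimethoxycarbenium ion so formed is captured by the silyl enol ether carbon that bears bromine (the future C4a), the two events together being an asynchronous [4+2] addition to 14 that returns the silyl triflate. The closest known reaction types are the Diels–Alder additions of 1,1-dialkoxy-3-silyloxy dienes to haloquinones, the annulations of silyloxy dienes onto acceptor-substituted chromones to xanthones and the additions of silyl enol ethers to 4-silyloxypyrylium and 4-silyloxybenzopyrylium salts. Ring A closes as a six-membered carbocycle, in the stepwise limit by 6-(enolexo)-exo-trig attack of C4a on the C5 carbenium carbon and in the concerted limit by suprafacial [4+2] addition. The silyl triflate then ionizes the C5 ketal (methoxide leaves as the silyl methyl ether, H-8 goes to 2,6-lutidine) and DBU removes HBr across C4a–C8a, an elimination driven by aromatization, which leaves OMe on C5, prenyl on C6 and the silyl ether on C7 without any step having to tell C6 from C8 or O5 from O7. No stereocenter is kept: C4a and C8a of 14 arise cis because both new bonds enter the same face of the ring double bond, and both centers vanish on aromatization. The selectivity needed is attack at the pyrylium carbon next to C–Br and not at the one next to C–aryl, and it is secured by the inductive pull of bromine on its side and by the twisted ring B, whose ortho triisopropylsilyloxy group covers the other alpha carbon.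

Step 10
Reactants: 15 7-(tert-butyldimethylsilyloxy)-5-methoxy-6-prenyl-3-[2,4-bis(triisopropylsilyloxy)phenyl]-4H-chromen-4-one
Product: 16 target 3-(2,4-dihydroxyphenyl)-7-hydroxy-5-methoxy-6-(3-methylbut-2-en-1-yl)-4H-chromen-4-one
Conditions: TBAF (3.5 equiv), AcOH (3.5 equiv), THF, 0 °C to rt
Reagents that add atoms: none
Why: Fluoride-induced cleavage of aryl silyl ethers, buffered with acetic acid so that neither the chromone ring nor the prenyl group meets strong base or acid; the methyl ether at C5 is untouched.

**Compound list**

1 | 4-bromoresorcinol (4-bromobenzene-1,3-diol) | Oc1ccc(Br)c(O)c1 | starting material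
2 | 1-bromo-2,4-bis(triisopropylsilyloxy)benzene | CC(C)[Si](Oc1ccc(Br)c(O[Si](C(C)C)(C(C)C)C(C)C)c1)(C(C)C)C(C)C | intermediate
3 | 2-[2,4-bis(triisopropylsilyloxy)phenyl]-4,4,5,5-tetramethyl-1,3,2-dioxaborolane | CC(C)[Si](Oc1ccc(B2OC(C)(C)C(C)(C)O2)c(O[Si](C(C)C)(C(C)C)C(C)C)c1)(C(C)C)C(C)C | intermediate
4 | 4H-pyran-4-one | O=c1ccocc1 | starting material
5 | 3,5-dibromo-4H-pyran-4-one | O=c1c(Br)cocc1Br | intermediate
6 | 3-bromo-5-[2,4-bis(triisopropylsilyloxy)phenyl]-4H-pyran-4-one | O=c1c(Br)cocc1-c1ccc(O[Si](C(C)C)(C(C)C)C(C)C)cc1O[Si](C(C)C)(C(C)C)C(C)C | intermediate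
7 | 5-bromo-2-methylpent-2-ene (homoprenyl bromide) | CC(C)=CCCBr | starting material
8 | (4-methylpent-3-en-1-yl)magnesium bromide | CC(C)=CCC[Mg]Br | intermediate (not isolated)
9 | 1,1,1-trimethoxy-5-methylhex-4-ene (trimethyl ortho-5-methylhex-4-enoate) | CC(C)=CCCC(OC)(OC)OC | intermediate
10 | 1,1-dimethoxy-5-methylhexa-1,4-diene | COC(OC)=CCC=C(C)C | intermediate
11 | 3-(dimethoxymethylene)-6-methylhept-5-en-2-one (4,4-dimethoxy-3-prenylbut-3-en-2-one) | CC(=O)C(CC=C(C)C)=C(OC)OC | intermediate
12 | 3-(tert-butyldimethylsilyloxy)-1,1-dimethoxy-2-(3-methylbut-2-en-1-yl)buta-1,3-diene | COC(OC)=C(CC=C(C)C)C(=C)O[Si](C)(C)C(C)(C)C | intermediate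
13 | 3-bromo-4-(tert-butyldimethylsilyloxy)-5-[2,4-bis(triisopropylsilyloxy)phenyl]pyrylium triflate | CC(C)(C)[Si](C)(C)Oc1c(Br)c[o+]cc1-c1ccc(O[Si](C(C)C)(C(C)C)C(C)C)cc1O[Si](C(C)C)(C(C)C)C(C)C.[O-]S(=O)(=O)C(F)(F)F | intermediate (not isolated)
14 | racemic cis-fused adduct 4a-bromo-7-(tert-butyldimethylsilyloxy)-5,5-dimethoxy-6-prenyl-3-[2,4-bis(triisopropylsilyloxy)phenyl]-4a,5,8,8a-tetrahydro-4H-chromen-4-one, H-8a and Br on the same face (one enantiomer drawn) | Br[C@]12C(=O)C(c3ccc(O[Si](C(C)C)(C(C)C)C(C)C)cc3O[Si](C(C)C)(C(C)C)C(C)C)=CO[C@H]1CC(O[Si](C)(C)C(C)(C)C)=C(CC=C(C)C)C2(OC)OC | intermediate (not isolated)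
15 | 7-(tert-butyldimethylsilyloxy)-5-methoxy-6-prenyl-3-[2,4-bis(triisopropylsilyloxy)phenyl]-4H-chromen-4-one | COc1c(CC=C(C)C)c(O[Si](C)(C)C(C)(C)C)cc2occ(-c3ccc(O[Si](C(C)C)(C(C)C)C(C)C)cc3O[Si](C(C)C)(C(C)C)C(C)C)c(=O)c12 | intermediate
16 | 3-(2,4-dihydroxyphenyl)-7-hydroxy-5-methoxy-6-(3-methylbut-2-en-1-yl)-4H-chromen-4-one (CNP0121160.0) | COc1c(CC=C(C)C)c(O)cc2occ(-c3ccc(O)cc3O)c(=O)c12 | target

**Count and risks**

Total step count: 10. Longest linear sequence: 6 steps (steps 5 to 10, from 7 to 16).

Steps most likely to fail:

1. Step 9 (proposed new method). The diene may add at the alpha carbon next to ring B, which gives an adduct that cannot aromatize. The dimethoxycarbenium ion may be demethylated before the ring closes. Loss of HBr may stall because H-8a and bromine are cis.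
Fallback with known chemistry, setting out from boronate 3 and coming back at 15: ring A is taken from a benzene derivative and ring B is joined last. Commercial 2',4'-dihydroxy-6'-methoxyacetophenone is silylated at the non-chelated hydroxyl (TBSCl, imidazole, DMF) to 4'-(tert-butyldimethylsilyloxy)-2'-hydroxy-6'-methoxyacetophenone F1. Mitsunobu etherification of the chelated hydroxyl with prenol (PPh3, DIAD, THF) gives 4'-(tert-butyldimethylsilyloxy)-6'-methoxy-2'-(prenyloxy)acetophenone F2. Heating in N,N-diethylaniline at about 200 °C moves the prenyl group by a Claisen and then a Cope shift to the para position, between the silyloxy and the methoxy carbon, and gives 4'-(tert-butyldimethylsilyloxy)-2'-hydroxy-6'-methoxy-5'-prenylacetophenone F3. Condensation with DMF dimethyl acetal gives the enaminone (E)-3-(dimethylamino)-1-[4-(tert-butyldimethylsilyloxy)-2-hydroxy-6-methoxy-5-prenylphenyl]prop-2-en-1-one F4. Iodine closes it to 7-(tert-butyldimethylsilyloxy)-3-iodo-5-methoxy-6-prenylchromone F5. Suzuki–Miyaura coupling of F5 with 3 (Pd(OAc)2, SPhos, K3PO4, toluene/H2O) gives 15.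

2. Step 4. The coupling may run on to the 3,5-diaryl pyranone, the hindered electron-rich boronate may lose boron to water, and aqueous base may open the pyranone ring.
Fallback setting out from 4 and coming back at 6: the two alpha positions are told apart by the halogen. One equivalent of bromine and then Et3N give 3-bromo-4H-pyran-4-one F6. Iodine monochloride and then Et3N give 3-bromo-5-iodo-4H-pyran-4-one F7. Coupling of F7 with 3 (Pd(PPh3)4, Na2CO3, DME/H2O, rt) should take place at the C–I bond only and gives 6.

3. Step 6. The ketene acetal may condense with the dialkoxycarbenium ion from which it is formed, or may be hydrolysed to the methyl ester during isolation.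
Fallback setting out from 7 and coming back at 10: the ketene acetal is made by olefination, with no carbenium ion present. Kornblum-type oxidation of 7 with trimethylamine N-oxide in DMSO gives 4-methylpent-3-enal F8. (Dimethoxymethyl)diphenylphosphine oxide F9, made from chlorodiphenylphosphine and trimethyl orthoformate, is lithiated (LiN(iPr)2, THF, −100 °C) and added to F8 to give racemic 1-(diphenylphosphoryl)-1,1-dimethoxy-5-methylhex-4-en-2-ol F10. KOtBu then brings about the Horner–Wittig elimination to 10.

**Further compounds**

F1 | step 9 | 4'-(tert-butyldimethylsilyloxy)-2'-hydroxy-6'-methoxyacetophenone | CC(=O)c1c(O)cc(O[Si](C)(C)C(C)(C)C)cc1OC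
F2 | step 9 | 4'-(tert-butyldimethylsilyloxy)-6'-methoxy-2'-(prenyloxy)acetophenone | CC(=O)c1c(OCC=C(C)C)cc(O[Si](C)(C)C(C)(C)C)cc1OC
F3 | step 9 | 4'-(tert-butyldimethylsilyloxy)-2'-hydroxy-6'-methoxy-5'-prenylacetophenone | CC(=O)c1c(O)cc(O[Si](C)(C)C(C)(C)C)c(CC=C(C)C)c1OC
F4 | step 9 | (E)-3-(dimethylamino)-1-[4-(tert-butyldimethylsilyloxy)-2-hydroxy-6-methoxy-5-prenylphenyl]prop-2-en-1-one | CN(C)/C=C/C(=O)c1c(O)cc(O[Si](C)(C)C(C)(C)C)c(CC=C(C)C)c1OC
F5 | step 9 | 7-(tert-butyldimethylsilyloxy)-3-iodo-5-methoxy-6-prenylchromone | COc1c(CC=C(C)C)c(O[Si](C)(C)C(C)(C)C)cc2occ(I)c(=O)c12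
F6 | step 4 | 3-bromo-4H-pyran-4-one | O=c1ccocc1Br
F7 | step 4 | 3-bromo-5-iodo-4H-pyran-4-one | O=c1c(Br)cocc1I
F8 | step 6 | 4-methylpent-3-enal | CC(C)=CCC=O
F9 | step 6 | (dimethoxymethyl)diphenylphosphine oxide | COC(OC)P(=O)(c1ccccc1)c1ccccc1
F10 | step 6 | racemic 1-(diphenylphosphoryl)-1,1-dimethoxy-5-methylhex-4-en-2-ol (one enantiomer drawn) | COC(OC)([C@@H](O)CC=C(C)C)P(=O)(c1ccccc1)c1ccccc1
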